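**Retrosynthetic overview**
- Target ⇐ its diacetate/TBS ether by global deprotection; no ring is built (the arene is bought; the only ring formed is a transient oxirane).
- Benzyl–alkenyl bond C1′–C2′ and the C3′–CH3 bond: Zr-catalysed methylalumination of a terminal alkyne, then Pd benzylation with 2-(bromomethyl)-6-methylhydroquinone diacetate (from 2,6-dimethylhydroquinone).
- Alkyne ⇐ β-silyloxy methyl ester (DIBAL-H, then Ohira–Bestmann).
- Key step: the C5′–O bond and the only stereocentre come from asymmetric aminocatalytic epoxidation of a 2,4-dienal, followed in the same flask by NHC redox opening to the β-hydroxy ester.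
- Dienal ⇐ (2E,6E)-farnesol (oxidation, two-carbon Wittig homologation); all E-alkenes of the farnesyl part are bought.

Assumption: the (S)-diarylprolinol silyl ether delivers the peroxide anti to its diaryl(silyloxy)methyl arm on the s-trans E-iminium ion, which is worked out here from the steric model rather than taken from a reported example; the configuration and ee of 5 are checked by Mosher ester analysis (C1′–C16′ are side-chain locants of the target counted from the arene).

**Step 1**
Reactants: 1 (2E,6E)-farnesol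
Product: 2 (2E,6E)-farnesal
Conditions: MnO2 (15 equiv), CH2Cl2, rt
Reagents that add atoms: none
Why: Activated MnO2 oxidises only the allylic primary alcohol (allylic oxidation) and leaves the 2E geometry and the isolated trisubstituted alkenes untouched.

**Step 2**
Reactants: 2 (2E,6E)-farnesal
Product: 3 (2E,4E,8E)-5,9,13-trimethyltetradeca-2,4,8,12-tetraenal
Conditions: Ph3P=CHCHO (1.3 equiv), toluene, 90 °C
Reagents that add atoms: (triphenylphosphoranylidene)acetaldehyde, O=CC=P(c1ccccc1)(c1ccccc1)c1ccccc1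
Why: Wittig olefination with the stabilised formylmethylene ylide is E-selective, and the doubly conjugated product is less electrophilic than 2, so the two-carbon homologation stops at the (2E,4E)-dienal.

**Step 3**
Reactants: 3 (2E,4E,8E)-5,9,13-trimethyltetradeca-2,4,8,12-tetraenal
Product: 5 methyl (3S,4E,8E)-3-hydroxy-5,9,13-trimethyltetradeca-4,8,12-trienoate, via epoxy aldehyde 4 (not isolated)
Conditions: (S)-2-{bis[3,5-bis(trifluoromethyl)phenyl][(trimethylsilyl)oxy]methyl}pyrrolidine (10 mol%), 35% aq H2O2 (1.3 equiv), CH2Cl2, rt; phase cut, Na2SO4; then 3-benzyl-4,5-dimethylthiazolium chloride (10 mol%), iPr2NEt (10 mol%), MeOH (5 equiv), CH2Cl2, 30 °C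
Reagents that add atoms: hydrogen peroxide, OO; methanol, CO
Why: Proposed new method: a one-flask aminocatalytic epoxidation/NHC internal-redox esterification, a sequence of simple β-alkyl and β-aryl enals, is applied here to a δ,δ-disubstituted polyprenyl 2,4-dienal; the s-trans E-dienyl iminium ion of 3 takes up HOO− at C3 (1,4) rather than at the fully substituted C5 (1,6), anti to the diaryl(silyloxy)methyl arm of the (S)-catalyst, and the enamine closes on the O–O bond (Weitz–Scheffer) to the trans-(2S,3R)-oxirane 4, which forms both C–O bonds and fixes the future C5′ centre; the thiazolylidene then adds to the formyl group, the Breslow intermediate opens the oxirane at Cα–O only (E1cB type), and the acyl azolium is methanolysed to 5 with the C3–O bond and its configuration untouched; closest known reactions: amine-catalysed asymmetric epoxidation of enals with H2O2 and NHC-catalysed redox esterification of α,β-epoxy aldehydes.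

**Step 4**
Reactants: 5 methyl (3S,4E,8E)-3-hydroxy-5,9,13-trimethyltetradeca-4,8,12-trienoate
Product: 6 methyl (3S,4E,8E)-3-[(tert-butyldimethylsilyl)oxy]-5,9,13-trimethyltetradeca-4,8,12-trienoate
Conditions: TBSCl (1.5 equiv), imidazole (3 equiv), DMF, rt
Reagents that add atoms: tert-butyldimethylsilyl chloride, CC(C)(C)[Si](C)(C)Cl
Why: Standard silyl protection masks the β-hydroxyl so that the derived aldehyde cannot undergo retro-aldol cleavage in step 5; the stereocentre is not involved.

**Step 5**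
Reactants: 6 methyl (3S,4E,8E)-3-[(tert-butyldimethylsilyl)oxy]-5,9,13-trimethyltetradeca-4,8,12-trienoate
Product: 8 tert-butyldimethyl{[(4S,5E,9E)-6,10,14-trimethylpentadeca-5,9,13-trien-1-yn-4-yl]oxy}silane, via silyloxy aldehyde 7 (not isolated)
Conditions: DIBAL-H (1.15 equiv), CH2Cl2, −78 °C; then MeOH, K2CO3 (3 equiv), dimethyl (1-diazo-2-oxopropyl)phosphonate (1.5 equiv), −78 °C → rt; Rochelle salt work-up
Reagents that add atoms: dimethyl (1-diazo-2-oxopropyl)phosphonate, COP(=O)(OC)C(=[N+]=[N-])C(C)=O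
Why: DIBAL-H at −78 °C stops at the tetrahedral aluminium hemiacetal, methanol releases aldehyde 7, and the Ohira–Bestmann variant of the Seyferth–Gilbert homologation converts it in the same flask into the terminal alkyne; the stereocentre is β to the carbonyl and is not epimerised.

**Step 6**
Reactants: 9 2,6-dimethylbenzene-1,4-diol
Product: 10 2,6-dimethyl-1,4-phenylene diacetate
Conditions: Ac2O (2.5 equiv), pyridine, DMAP (cat.), CH2Cl2, rt
Reagents that add atoms: acetic anhydride, CC(=O)OC(C)=O
Why: Acetylation of both phenols (acyl transfer) deactivates the ring towards bromine and oxidation in the next step.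

**Step 7**
Reactants: 10 2,6-dimethyl-1,4-phenylene diacetate
Product: 11 2-(bromomethyl)-6-methyl-1,4-phenylene diacetate
Conditions: NBS (1.0 equiv), AIBN (5 mol%), PhCF3, 85 °C
Reagents that add atoms: N-bromosuccinimide, O=C1CCC(=O)N1Br
Why: Wohl–Ziegler benzylic bromination; the two methyl groups are equivalent by symmetry, the acetoxy groups suppress ring bromination, and one equivalent of NBS holds the reaction at the monobromide (unreacted 10 is recycled).

**Step 8**
Reactants: 8 tert-butyldimethyl{[(4S,5E,9E)-6,10,14-trimethylpentadeca-5,9,13-trien-1-yn-4-yl]oxy}silane; 11 2-(bromomethyl)-6-methyl-1,4-phenylene diacetate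
Product: 13 2-[(2E,5S,6E,10E)-5-[(tert-butyldimethylsilyl)oxy]-3,7,11,15-tetramethylhexadeca-2,6,10,14-tetraen-1-yl]-6-methyl-1,4-phenylene diacetate, via alkenylalane 12 (not isolated)
Conditions: Me3Al (2.5 equiv), Cp2ZrCl2 (20 mol%), H2O (1 equiv), CH2Cl2, −20 → 0 °C; excess Me3Al removed in vacuo; then 11 (1.1 equiv), Pd(PPh3)4 (5 mol%), THF, rt
Reagents that add atoms: trimethylaluminium, C[Al](C)C
Why: Negishi zirconium-catalysed methylalumination adds Me and Al syn across the terminal alkyne (Me to the internal carbon), and the alkenylalane is benzylated with retention under Pd catalysis (Negishi coupling), which sets the 2E trisubstituted alkene; the trisubstituted alkenes and the silyl ether do not react.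

**Step 9**
Reactants: 13 2-[(2E,5S,6E,10E)-5-[(tert-butyldimethylsilyl)oxy]-3,7,11,15-tetramethylhexadeca-2,6,10,14-tetraen-1-yl]-6-methyl-1,4-phenylene diacetate
Product: 15 2-[(2E,5S,6E,10E)-5-hydroxy-3,7,11,15-tetramethylhexadeca-2,6,10,14-tetraen-1-yl]-6-methylbenzene-1,4-diol, via hydroquinone silyl ether 14 (not isolated)
Conditions: K2CO3 (0.3 equiv), MeOH–THF (degassed), 0 °C → rt, Ar; concentrate; then TBAF (3 equiv), THF, rt; aq NH4Cl/Na2S2O4 work-up
Reagents that add atoms: none
Why: Base-catalysed methanolysis of the two aryl acetates (transesterification) followed by fluoride desilylation releases the hydroquinone and the C5′ alcohol under non-acidic, air-free conditions, so the allylic alcohol, the skipped polyene and the stereocentre are untouched.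

**Compound list**
1 | (2E,6E)-farnesol | CC(C)=CCC/C(C)=C/CC/C(C)=C/CO | starting material
2 | (2E,6E)-farnesal | CC(C)=CCC/C(C)=C/CC/C(C)=C/C=O | intermediate
3 | (2E,4E,8E)-5,9,13-trimethyltetradeca-2,4,8,12-tetraenal | CC(C)=CCC/C(C)=C/CC/C(C)=C/C=C/C=O | intermediate
4 | (2S,3R)-3-[(1E,5E)-2,6,10-trimethylundeca-1,5,9-trien-1-yl]oxirane-2-carbaldehyde (trans-epoxy aldehyde, not isolated) | CC(C)=CCC/C(C)=C/CC/C(C)=C/[C@H]1O[C@@H]1C=O | intermediate
5 | methyl (3S,4E,8E)-3-hydroxy-5,9,13-trimethyltetradeca-4,8,12-trienoate | CC(C)=CCC/C(C)=C/CC/C(C)=C/[C@@H](O)CC(=O)OC | intermediate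
6 | methyl (3S,4E,8E)-3-[(tert-butyldimethylsilyl)oxy]-5,9,13-trimethyltetradeca-4,8,12-trienoate | CC(C)=CCC/C(C)=C/CC/C(C)=C/[C@@H](O[Si](C)(C)C(C)(C)C)CC(=O)OC | intermediate
7 | (3S,4E,8E)-3-[(tert-butyldimethylsilyl)oxy]-5,9,13-trimethyltetradeca-4,8,12-trienal (not isolated) | CC(C)=CCC/C(C)=C/CC/C(C)=C/[C@@H](O[Si](C)(C)C(C)(C)C)CC=O | intermediate
8 | tert-butyldimethyl{[(4S,5E,9E)-6,10,14-trimethylpentadeca-5,9,13-trien-1-yn-4-yl]oxy}silane | CC(C)=CCC/C(C)=C/CC/C(C)=C/[C@@H](O[Si](C)(C)C(C)(C)C)CC#C | intermediate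
9 | 2,6-dimethylbenzene-1,4-diol (2,6-dimethylhydroquinone) | Cc1cc(O)cc(C)c1O | starting material
10 | 2,6-dimethyl-1,4-phenylene diacetate | CC(=O)Oc1cc(C)c(OC(C)=O)c(C)c1 | intermediate
11 | 2-(bromomethyl)-6-methyl-1,4-phenylene diacetate | CC(=O)Oc1cc(C)c(OC(C)=O)c(CBr)c1 | intermediate
12 | [(1E,4S,5E,9E)-4-[(tert-butyldimethylsilyl)oxy]-2,6,10,14-tetramethylpentadeca-1,5,9,13-tetraen-1-yl]dimethylalumane (not isolated) | CC(C)=CCC/C(C)=C/CC/C(C)=C/[C@@H](O[Si](C)(C)C(C)(C)C)C/C(C)=C/[Al](C)C | intermediate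
13 | 2-[(2E,5S,6E,10E)-5-[(tert-butyldimethylsilyl)oxy]-3,7,11,15-tetramethylhexadeca-2,6,10,14-tetraen-1-yl]-6-methyl-1,4-phenylene diacetate | CC(C)=CCC/C(C)=C/CC/C(C)=C/[C@@H](O[Si](C)(C)C(C)(C)C)C/C(C)=C/Cc1cc(OC(C)=O)cc(C)c1OC(C)=O | intermediate
14 | 2-[(2E,5S,6E,10E)-5-[(tert-butyldimethylsilyl)oxy]-3,7,11,15-tetramethylhexadeca-2,6,10,14-tetraen-1-yl]-6-methylbenzene-1,4-diol (not isolated) | CC(C)=CCC/C(C)=C/CC/C(C)=C/[C@@H](O[Si](C)(C)C(C)(C)C)C/C(C)=C/Cc1cc(O)cc(C)c1O | intermediate
15 | 2-[(2E,5S,6E,10E)-5-hydroxy-3,7,11,15-tetramethylhexadeca-2,6,10,14-tetraen-1-yl]-6-methylbenzene-1,4-diol (CNP0314458.1) | CC(C)=CCC/C(C)=C/CC/C(C)=C/[C@@H](O)C/C(C)=C/Cc1cc(O)cc(C)c1O | target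

**Step count and risks**
Total steps: 9. Longest linear sequence: 7 (steps 1–5, 8, 9); steps 6–7 make the aryl fragment.

The three steps most likely to fail are 3, 5 and 8.

Step 3 (the new step). The dienyl iminium ion can lose the 4E geometry through a trienamine, peroxide can add 1,6, and the β-hydroxy acyl azolium can dehydrate to the dienoate. The fallback uses known chemistry, sets out from 3 and comes back at 7. Luche reduction of 3 (NaBH4, CeCl3·7H2O, MeOH, 0 °C) gives the 2,4-dienol F1. Sharpless asymmetric epoxidation (Ti(OiPr)4, D-(−)-diethyl tartrate, TBHP, 4 Å MS, CH2Cl2, −20 °C) epoxidises only the allylic 2,3-alkene and gives the (2R,3R)-epoxy alcohol F2, so the centre is again set by C–O bond formation. Red-Al (THF, 0 °C) delivers hydride to C2 and gives the (3S)-1,3-diol F3. TBSOTf/2,6-lutidine gives the bis-TBS ether F4, HF·pyridine/pyridine (THF, 0 °C) frees the primary alcohol F5, and Dess–Martin oxidation (NaHCO3, CH2Cl2) gives aldehyde 7, which is homologated to 8 under the Ohira–Bestmann conditions of step 5.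

Step 5. The partial reduction can over-run, and aldehyde 7 can lose silanolate under K2CO3/MeOH to return dienal 3. The fallback sets out from 6 and comes back at 8. DIBAL-H at −78 °C with Rochelle salt work-up gives isolated 7. Base-free dibromo-olefination (CBr4, PPh3, Et3N, CH2Cl2, 0 °C) gives the 1,1-dibromoalkene F6, and n-BuLi (2.1 equiv, THF, −78 °C) then water gives alkyne 8 (Corey–Fuchs).

Step 8. Residual Me3Al can attack the aryl acetates, the allylic silyl ether can ionise under the Lewis-acidic conditions, and the alane–benzyl coupling can be slow. The fallback reverses the polarity of the benzyl–alkenyl bond; it sets out from 8 and 11 and comes back at 13. Alkenylalane 12, made as in step 8, is quenched with I2 (THF, −30 °C) to give the (E)-alkenyl iodide F7, which is purified free of aluminium. Zinc insertion into 11 (Zn dust, LiCl, THF, rt) gives the benzylzinc bromide F8, and Negishi coupling of F7 with F8 (Pd(OAc)2/SPhos, THF, rt) gives 13.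

**Further compounds**
F1 | step 3 | (2E,4E,8E)-5,9,13-trimethyltetradeca-2,4,8,12-tetraen-1-ol | CC(C)=CCC/C(C)=C/CC/C(C)=C/C=C/CO
F2 | step 3 | [(2R,3R)-3-[(1E,5E)-2,6,10-trimethylundeca-1,5,9-trien-1-yl]oxiran-2-yl]methanol | CC(C)=CCC/C(C)=C/CC/C(C)=C/[C@H]1O[C@@H]1CO
F3 | step 3 | (3S,4E,8E)-5,9,13-trimethyltetradeca-4,8,12-triene-1,3-diol | CC(C)=CCC/C(C)=C/CC/C(C)=C/[C@@H](O)CCO
F4 | step 3 | (3S,4E,8E)-1,3-bis[(tert-butyldimethylsilyl)oxy]-5,9,13-trimethyltetradeca-4,8,12-triene | CC(C)=CCC/C(C)=C/CC/C(C)=C/[C@@H](O[Si](C)(C)C(C)(C)C)CCO[Si](C)(C)C(C)(C)C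
F5 | step 3 | (3S,4E,8E)-3-[(tert-butyldimethylsilyl)oxy]-5,9,13-trimethyltetradeca-4,8,12-trien-1-ol | CC(C)=CCC/C(C)=C/CC/C(C)=C/[C@@H](O[Si](C)(C)C(C)(C)C)CCO
F6 | step 5 | tert-butyl{[(4S,5E,9E)-1,1-dibromo-6,10,14-trimethylpentadeca-1,5,9,13-tetraen-4-yl]oxy}dimethylsilane | CC(C)=CCC/C(C)=C/CC/C(C)=C/[C@@H](O[Si](C)(C)C(C)(C)C)CC=C(Br)Br
F7 | step 8 | tert-butyl{[(1E,4S,5E,9E)-1-iodo-2,6,10,14-tetramethylpentadeca-1,5,9,13-tetraen-4-yl]oxy}dimethylsilane | CC(C)=CCC/C(C)=C/CC/C(C)=C/[C@@H](O[Si](C)(C)C(C)(C)C)C/C(C)=C/I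
F8 | step 8 | [2,5-bis(acetyloxy)-3-methylbenzyl]zinc bromide | CC(=O)Oc1cc(C)c(OC(C)=O)c(C[Zn]Br)c1
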